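All constants were drawn at random within sensible limits; the run is a simulation.

Beside elm stood a neighbour with 1.50 equiv of G, so I wanted a reckoning that could be carried from one flask to the other.

    Z + G → Z.G (k1 = 0.0165 L mol⁻¹ s⁻¹)
    Z + G → E (k2 = 0.00574 L mol⁻¹ s⁻¹)
    G + Z.G → G.Z.G (k3 = 7.52 × 10⁻⁴ L mol⁻¹ s⁻¹)
    G + E → G.Z.G (k4 = 0.00969 L mol⁻¹ s⁻¹)
    Z.G ⇌ D (K5 = 0.37, k5 = 0.00103 s⁻¹)

| flask | Z | G | time | remark |
|---|---|---|---|---|
| larch | 0.10 M (fed, over 8.0 min) | 0.900 equiv | 2.5 h | all else is in the flask from the start; the feed brings no volume worth counting |
| maple | 0.10 M | 0.900 equiv (fed, over 30 min) | 2.5 h | all else is in the flask from the start; the feed brings no volume worth counting |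
| alder | 0.10 M (fed, over 30 min) | 0.900 equiv | 2.5 h | all else is in the flask from the start; the feed brings no volume worth counting |
| elm | 0.10 M | 0.900 equiv | 2.5 h | everything together at the start |

- the flask with the highest amount of Z.G, in percent of the Z charged ("all alike" if they lie within 1.5 percentage points) (larch / maple / alder / elm / all alike)
- final Z.G, as a percentage of the Z charged, in larch
- final Z.G, as a percentage of the Z charged, in maple
- final Z.G, as a percentage of the Z charged, in alder
- final Z.G, as a percentage of the Z charged, in elm

I began by freezing what hardly moves. Step 5 relaxes in 4.37 min, far shorter than the 2.5 h of the run, so I took Z.G and D as one pool and held φ, the frozen share of Z.G in that pool, at 73.0%. Z splits between pool and E in the ratio of 2.9, which sends a fraction b = 74.2% to the pool. With G as limiting reagent and no G spent on a second addition, elm would hold 48.7% of Z.G.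

But each G.Z.G takes a second G, so if I assumed G consumed to the end in elm, the fraction z of Z left equalled 10.0% plus G.Z.G, both counted against the Z charged. I guessed z = 20.0%, twice that gap. Step 3 acts on Z.G, which I held at φ of the pool, so the pool drains at ρ = 0.0247 of the rate constant with which Z goes. The textbook chain result then gives a pool of b/(1−ρ)·(z^ρ−z) = 57.9%, and Z.G of 42.3% in elm, which I committed to. Each G step is first order in G, so I gave maple the same figure. Larch and alder I did not reckon.

The weak link was the guessed z. The same chain result for E in elm, with ratio 0.436, gave 13.5%. The balance then left enough G.Z.G to put z at 18.6%, and my estimate of Z.G in elm became 43.0%.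

The forecast said all alike, with 42.4% in larch, 42.6% in maple, 41.7% in alder and 42.6% in elm: “The spread is about 1 point, so all alike”.

The flasks gave all alike: 42.5% in larch, 42.6% in maple, 41.7% in alder and 42.6% in elm. Elm held Z at 19.1% after 2.50 h, against the 18.6% of my reckoning. Alder, which I had not reckoned, left a pool of 57.1% once its Z, E and G.Z.G are subtracted, and φ turns that into 41.7% of Z.G.

In the neighbour with 1.50 equiv of G, Z stood at 0.138%, and φ with the chain result gives 47.1% of Z.G. The computed flask holds 46.9%.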